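**Strategy.** The oxolane ring is disconnected at the C3–C4 bond, between the methyl carbinol carbon C3 and the ring CH2 (C4). The key step joins allylic alcohol 3 with ethyl vinyl ether under divalent palladium: alkoxypalladation makes the O1–C5 acetal bond, then 5-exo carbopalladation of the vinyl group closes the ring at C3–C4 and β-hydride elimination leaves a 3-methylidene group. It exploits the fact that C4 is an unsubstituted CH2 lying between the O-bearing C5 and the oxygenated quaternary C3, so C5 can be a temporary ethyl acetal and C3 an exocyclic alkene. Markovnikov hydration then sets C3, and acetal substitution by an alkenyltrifluoroborate sets C5.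

Key step: step 2

Remark: oxolane atoms are numbered O1, C2 (bears the aryloxymethyl group), C3, C4, C5.
Remark: (R)-2-ethenyloxirane is assumed to be purchasable in enantiopure form.
Remark: compounds 7 and 8 are carried as mixtures of epimers at the acetal carbon C5, which is re-set in step 4.

**Step 1**
Reactants: 1 isofraxidin (7-hydroxy-6,8-dimethoxy-2H-chromen-2-one); 2 (R)-2-ethenyloxirane
Product: 3 7-{[(2R)-2-hydroxybut-3-en-1-yl]oxy}-6,8-dimethoxy-2H-chromen-2-one
Conditions: Cs2CO3 (0.2 equiv), 2 (2 equiv), DMF, 70 °C, sealed tube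
Reagents that add atoms: none
Why: Base-catalysed SN2 opening of the epoxide by the phenoxide should occur at the unsubstituted terminal carbon, so the stereocenter is not touched and the (R) configuration of 2 is carried into 3.

**Step 2**
Reactants: 3 7-{[(2R)-2-hydroxybut-3-en-1-yl]oxy}-6,8-dimethoxy-2H-chromen-2-one; 4 ethyl vinyl ether
Product: 7 7-{[(2R)-5-ethoxy-3-methylideneoxolan-2-yl]methoxy}-6,8-dimethoxy-2H-chromen-2-one (both C5 epimers), via alkoxypalladation adduct 5 (not isolated), via cyclized alkylpalladium acetate 6 (not isolated)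
Conditions: Pd(OAc)2 (10 mol %), Cu(OAc)2 (2.5 equiv), 4 (10 equiv), MeCN, 25 °C
Reagents that add atoms: none
Why: Pd(OAc)2 activates the electron-rich double bond of 4, the hydroxyl of 3 adds to its oxygen-bearing carbon (alkoxypalladation) to give σ-alkylpalladium 5 with the O1–C5 acetal bond in place, syn migratory insertion of the tethered vinyl group then forms the C3–C4 bond, and syn β-hydride elimination of the single β-hydrogen (C3–H) of 6 releases the exocyclic alkene while Cu(OAc)2 returns zerovalent palladium to the divalent state. The closest known reaction type is the oxidative alkoxypalladation–carbopalladation coupling of allylic alcohols with vinyl ethers to 2-alkoxy-4-methylideneoxolanes, an oxidative Heck-type cascade. The oxolane ring is closed in the 5-exo-trig mode, the alkylpalladium carbon C4 adding to the internal alkene carbon C3. No stereocenter of the target is created: C2 is not touched and keeps the configuration of 3, C3 becomes sp2, and the acetal carbon C5 forms as both epimers, which converge in step 4. The step needs alkoxypalladation at the vinyl ether and not at the allylic alkene, insertion faster than β-alkoxide elimination (vinyl exchange), 5-exo over 6-endo closure and no migration of the new alkene into the ring; these should be secured by the far higher reactivity of the enol ether towards palladium-activated attack, the three-atom tether that holds the vinyl group next to palladium, and the acetate-buffered, rapidly reoxidized medium.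

**Step 3**
Reactants: 7 7-{[(2R)-5-ethoxy-3-methylideneoxolan-2-yl]methoxy}-6,8-dimethoxy-2H-chromen-2-one
Product: 8 7-{[(2S,3R)-5-ethoxy-3-hydroxy-3-methyloxolan-2-yl]methoxy}-6,8-dimethoxy-2H-chromen-2-one (both C5 epimers)
Conditions: Co(acac)2 (20 mol %), PhSiH3 (2.5 equiv), O2 (1 atm), THF, 0 → 23 °C
Reagents that add atoms: dioxygen, O=O
Why: In this Mukaiyama hydration, hydrogen-atom transfer from a cobalt hydride to the terminal CH2 should give the tertiary C3 radical (Markovnikov), which should capture O2 on the ring face anti to the neighbouring C2 aryloxymethyl group before in-situ reduction of the peroxide by the silane, setting the (3R) carbinol with OH trans to the C2 substituent; the 1,1-disubstituted alkene should react ahead of the conjugated pyranone C=C.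

**Step 4**
Reactants: 8 7-{[(2S,3R)-5-ethoxy-3-hydroxy-3-methyloxolan-2-yl]methoxy}-6,8-dimethoxy-2H-chromen-2-one; 9 potassium trifluoro(2-methylprop-1-en-1-yl)borate
Product: 11 7-{[(2S,3R,5R)-3-hydroxy-3-methyl-5-(2-methylprop-1-en-1-yl)oxolan-2-yl]methoxy}-6,8-dimethoxy-2H-chromen-2-one, via oxocarbenium ion 10 (not isolated)
Conditions: 9 (2 equiv), BF3·OEt2 (3 equiv), MeCN, −20 → 0 °C; aq NaHCO3 work-up
Reagents that add atoms: none
Why: In this Lewis-acid-promoted acetal substitution (C-glycosylation type) with an alkenyltrifluoroborate, BF3 ionizes the ethoxy group of either epimer to the cyclic oxocarbenium ion 10, and the alkenyldifluoroborane formed in the flask should deliver the 2-methylprop-1-enyl group to C5 by inside attack on the envelope that has the C3 oxygen pseudoaxial and the C3 methyl pseudoequatorial (possibly helped by boron binding to the 3-OH), placing it cis to the 3-OH and trans to the C2 substituent, which is (5R).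

**Compound list**
1 | isofraxidin (7-hydroxy-6,8-dimethoxy-2H-chromen-2-one) | COc1cc2ccc(=O)oc2c(OC)c1O | starting material
2 | (R)-2-ethenyloxirane | C=C[C@@H]1CO1 | starting material
3 | 7-{[(2R)-2-hydroxybut-3-en-1-yl]oxy}-6,8-dimethoxy-2H-chromen-2-one | COc1cc2ccc(=O)oc2c(OC)c1OC[C@@H](C=C)O | intermediate
4 | ethyl vinyl ether (ethoxyethene) | C=COCC | starting material
5 | alkoxypalladation adduct: acetato(2-ethoxy-2-{[(2R)-1-[(6,8-dimethoxy-2-oxo-2H-chromen-7-yl)oxy]but-3-en-2-yl]oxy}ethyl)palladium | COc1cc2ccc(=O)oc2c(OC)c1OC[C@@H](C=C)OC(C[Pd]OC(C)=O)OCC | intermediate (not isolated)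
6 | cyclized alkylpalladium acetate: acetato{[(2R)-2-{[(6,8-dimethoxy-2-oxo-2H-chromen-7-yl)oxy]methyl}-5-ethoxyoxolan-3-yl]methyl}palladium | COc1cc2ccc(=O)oc2c(OC)c1OC[C@@H]1OC(OCC)CC1C[Pd]OC(C)=O | intermediate (not isolated)
7 | 7-{[(2R)-5-ethoxy-3-methylideneoxolan-2-yl]methoxy}-6,8-dimethoxy-2H-chromen-2-one (C5 epimers) | COc1cc2ccc(=O)oc2c(OC)c1OC[C@@H]1OC(OCC)CC1=C | intermediate
8 | 7-{[(2S,3R)-5-ethoxy-3-hydroxy-3-methyloxolan-2-yl]methoxy}-6,8-dimethoxy-2H-chromen-2-one (C5 epimers) | COc1cc2ccc(=O)oc2c(OC)c1OC[C@@H]1OC(OCC)C[C@@]1(C)O | intermediate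
9 | potassium trifluoro(2-methylprop-1-en-1-yl)borate | CC(C)=C[B-](F)(F)F.[K+] | starting material
10 | oxocarbenium ion: (2S,3R)-2-{[(6,8-dimethoxy-2-oxo-2H-chromen-7-yl)oxy]methyl}-3-hydroxy-3-methyl-3,4-dihydro-2H-furan-1-ium | COc1cc2ccc(=O)oc2c(OC)c1OC[C@@H]1[O+]=CC[C@@]1(C)O | intermediate (not isolated)
11 | 7-{[(2S,3R,5R)-3-hydroxy-3-methyl-5-(2-methylprop-1-en-1-yl)oxolan-2-yl]methoxy}-6,8-dimethoxy-2H-chromen-2-one | COc1cc2ccc(=O)oc2c(OC)c1OC[C@@H]1O[C@@H](C=C(C)C)C[C@@]1(C)O | target

**Total step count:** 4. **Longest linear sequence:** 4 steps (1 → 3 → 7 → 8 → 11).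

**Steps most likely to fail**

1. Step 2. Alkoxide elimination from 5 (vinyl exchange) may outrun the insertion, or the new exocyclic alkene may migrate into the ring and the acetal then lose ethanol to give a furan. Fallback, from 3 back to 7: bromoacetalization of 3 with NBS and ethyl vinyl ether (CH2Cl2, −20 °C) should give 7-{[(2R)-2-(2-bromo-1-ethoxyethoxy)but-3-en-1-yl]oxy}-6,8-dimethoxy-2H-chromen-2-one F1. A visible-light palladium-catalysed alkyl Heck cyclization (Pd(OAc)2, Xantphos, Cs2CO3, benzene, blue LEDs, 25 °C) should then close the same C3–C4 bond by 5-exo-trig attack of the C4 radical on the vinyl group and, after β-hydride elimination, return to 7.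

2. Step 3. Capture of O2 by the planar C3 radical may show poor facial selectivity, or hydrogen-atom transfer may also reach the pyranone alkene. Fallback, from 7 back to 8: dihydroxylation with the bulkier OsO4 (cat.)/NMO in acetone–water, anti to the C2 substituent, should give 7-{[(2S,3S)-5-ethoxy-3-hydroxy-3-(hydroxymethyl)oxolan-2-yl]methoxy}-6,8-dimethoxy-2H-chromen-2-one F2. Selective iodination of the primary hydroxyl (I2, PPh3, imidazole) should give 7-{[(2S,3R)-5-ethoxy-3-hydroxy-3-(iodomethyl)oxolan-2-yl]methoxy}-6,8-dimethoxy-2H-chromen-2-one F3, and radical deiodination (Bu3SnH, AIBN, benzene, 80 °C) should return to 8.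

3. Step 4. With the tertiary alcohol free, ion 10 may lose a C4 proton and aromatize to a furan, or facial control at C5 may be eroded. Fallback, from 8 back to 11: mild hydrolysis (PPTS, acetone–water) should give the lactol 7-{[(2S,3R)-3,5-dihydroxy-3-methyloxolan-2-yl]methoxy}-6,8-dimethoxy-2H-chromen-2-one F4. A Nozaki–Hiyama–Kishi addition of 1-bromo-2-methylprop-1-ene (CrCl2, NiCl2 cat., DMF) to its open hydroxy-aldehyde form should give 7-{[(2S,3R)-2,3,5-trihydroxy-3,7-dimethyloct-6-en-1-yl]oxy}-6,8-dimethoxy-2H-chromen-2-one F5 (C5 epimers). Acid-catalysed dehydrative cyclization (Bi(OTf)3 cat., CH2Cl2, 0 °C) through the dimethylallyl cation, with the C2 hydroxyl closing the O1–C5 bond, should converge both epimers on 11, the 2,5-trans isomer being favoured on equilibration.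

**Further compounds**
F1 | step 2 | 7-{[(2R)-2-(2-bromo-1-ethoxyethoxy)but-3-en-1-yl]oxy}-6,8-dimethoxy-2H-chromen-2-one | COc1cc2ccc(=O)oc2c(OC)c1OC[C@@H](C=C)OC(CBr)OCC
F2 | step 3 | 7-{[(2S,3S)-5-ethoxy-3-hydroxy-3-(hydroxymethyl)oxolan-2-yl]methoxy}-6,8-dimethoxy-2H-chromen-2-one | COc1cc2ccc(=O)oc2c(OC)c1OC[C@@H]1OC(OCC)C[C@@]1(CO)O
F3 | step 3 | 7-{[(2S,3R)-5-ethoxy-3-hydroxy-3-(iodomethyl)oxolan-2-yl]methoxy}-6,8-dimethoxy-2H-chromen-2-one | COc1cc2ccc(=O)oc2c(OC)c1OC[C@@H]1OC(OCC)C[C@@]1(CI)O
F4 | step 4 | 7-{[(2S,3R)-3,5-dihydroxy-3-methyloxolan-2-yl]methoxy}-6,8-dimethoxy-2H-chromen-2-one | COc1cc2ccc(=O)oc2c(OC)c1OC[C@@H]1OC(O)C[C@@]1(C)O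
F5 | step 4 | 7-{[(2S,3R)-2,3,5-trihydroxy-3,7-dimethyloct-6-en-1-yl]oxy}-6,8-dimethoxy-2H-chromen-2-one | COc1cc2ccc(=O)oc2c(OC)c1OC[C@@H]([C@](C)(O)CC(O)C=C(C)C)O
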